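Ring B is disconnected across C1'–C6'. Its pattern – phenols at C2' and C4' (meta), methoxy at C5', hydrogens at C3' and C6', and C1' bonded to C2 of the chromone (ring C) – is that of a folded 1,3,5-tricarbonyl chain, and the key step exploits exactly this alternation. One operation unmasks an aldehyde at C6', lets the doubly activated C1' methylene condense with it, closes ring B and aromatises it, leaving 5'-OMe distinct from the two phenols. The precursor is the 5,6,7,8-tetramethoxychromone bearing at C2 a 2,4-dioxohexyl chain with OMe at C5 and a dimethyl acetal at C6, assembled from a 2-acetonylchromone dianion and a Weinreb amide.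

Key step: step 8

Remark: 13, 14 and 16 each carry one stereocentre (the methoxy-bearing CH) and are used as racemates, because step 8 turns this carbon into the sp2 carbon C5'; the target is achiral. Chain carbons of 10, 15, 16 and 17 are labelled C1'–C6' as they end up in ring B.

Step 1
Reactants: 1 1,2,3,4-tetramethoxybenzene
Product: 4 2,3,4,5-tetramethoxyphenol, via (2,3,4,5-tetramethoxyphenyl)lithium 2 (not isolated), via dimethyl (2,3,4,5-tetramethoxyphenyl)boronate 3 (not isolated)
Conditions: n-BuLi, TMEDA, THF, 0 °C to rt; B(OMe)3, −78 °C to rt; 30% H2O2, AcOH, 0 °C to rt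
Reagents that add atoms: hydrogen peroxide, OO
Why: Directed ortho-lithiation at one of the two equivalent free ring positions, borate trapping and peroxide oxidation of the aryl boronate (aryl shift from boron to oxygen) is a standard arene-to-phenol sequence, and with only one kind of C–H there is no regiochemical question.

Step 2
Reactants: 4 2,3,4,5-tetramethoxyphenol
Product: 6 1-(2-hydroxy-3,4,5,6-tetramethoxyphenyl)ethanone, via difluoroboron chelate of the ketophenol 5 (not isolated)
Conditions: AcOH, BF3·OEt2, 85 °C; then H2O/MeOH, reflux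
Reagents that add atoms: acetic acid, CC(=O)O
Why: BF3-mediated Friedel–Crafts (Fries-type) acylation can only occur at the single unsubstituted carbon, which is ortho to the phenol, and the product should be held as its BF2 chelate 5 until aqueous methanol releases 6.

Step 3
Reactants: 6 1-(2-hydroxy-3,4,5,6-tetramethoxyphenyl)ethanone
Product: 8 5,6,7,8-tetramethoxy-2-methyl-4H-chromen-4-one, via 1-(2-hydroxy-3,4,5,6-tetramethoxyphenyl)butane-1,3-dione 7 (not isolated)
Conditions: NaH, EtOAc, THF, 65 °C; then conc. HCl, MeOH, 65 °C
Reagents that add atoms: ethyl acetate, CCOC(C)=O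
Why: Claisen condensation of the phenoxide–enolate of 6 with ethyl acetate should give β-diketone 7, and acid-catalysed cyclodehydration (phenol oxygen onto the distal carbonyl, loss of water) is the classical 2-methylchromone synthesis, under which aryl methyl ethers are stable.

Step 4
Reactants: 8 5,6,7,8-tetramethoxy-2-methyl-4H-chromen-4-one
Product: 10 5,6,7,8-tetramethoxy-2-(2-oxopropyl)-4H-chromen-4-one, via lithium dienolate of the 2-methylchromone 9 (not isolated)
Conditions: LiN(SiMe3)2, THF, −78 °C; MeC(O)N(OMe)Me, −78 to −30 °C; 1 M HCl, 0 °C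
Reagents that add atoms: N-methoxy-N-methylacetamide, CC(=O)N(C)OC
Why: The 2-methyl group of a chromone is a vinylogous methyl ketone, so the amide base should give lateral dienolate 9, and its C-acylation by the Weinreb amide stops at the ketone because the adduct does not collapse before the acidic quench (Weinreb ketone synthesis on a vinylogous enolate).

Step 5
Reactants: 11 methyl methoxyacetate
Product: 13 methyl 2,3,3-trimethoxypropanoate (racemic), via sodium enolate of methyl 2-methoxy-3-oxopropanoate 12 (not isolated)
Conditions: HCO2Me, NaOMe, THF, 0 °C to rt; then HC(OMe)3, HCl, MeOH, rt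
Reagents that add atoms: methyl formate, COC=O; trimethyl orthoformate, COC(OC)OC; methanol, CO
Why: Crossed Claisen formylation with non-enolisable methyl formate should give the stabilised enolate 12, which on acidification in methanol with trimethyl orthoformate is acetalised at the aldehyde carbon; the new stereocentre at C2 forms without control, giving the racemate, which suffices.

Step 6
Reactants: 13 methyl 2,3,3-trimethoxypropanoate (racemic)
Product: 14 N,2,3,3-tetramethoxy-N-methylpropanamide (racemic)
Conditions: MeNH(OMe)·HCl, i-PrMgCl, THF, −20 to 0 °C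
Reagents that add atoms: N,O-dimethylhydroxylamine hydrochloride, CNOC.Cl
Why: Aminolysis of the methyl ester by the chloromagnesium amide generated in the flask is the standard ester-to-Weinreb-amide conversion, and at −20 °C this weakly basic amide should not trigger β-elimination of methanol from the acetal; the stereocentre stays racemic.

Step 7
Reactants: 10 5,6,7,8-tetramethoxy-2-(2-oxopropyl)-4H-chromen-4-one; 14 N,2,3,3-tetramethoxy-N-methylpropanamide (racemic)
Product: 16 5,6,7,8-tetramethoxy-2-(5,6,6-trimethoxy-2,4-dioxohexyl)-4H-chromen-4-one (racemic), via dilithium dianion of the 2-acetonylchromone 15 (not isolated)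
Conditions: LiN(i-Pr)2 (2.1 equiv), THF, −78 to −20 °C; 14, −78 to −30 °C; AcOH, −78 °C, then H2O
Reagents that add atoms: none
Why: Two equivalents of amide base should remove first a C1' proton (flanked by the ketone and the vinylogous ester of ring C) and then a terminal methyl proton, and dianion 15 reacts at its less stabilised terminal carbon with the Weinreb amide (γ-acylation of a 1,3-dicarbonyl-type dianion, Claisen type), the chelated adduct keeping the acidic product from forming and quenching 15 before work-up; 16 is racemic at C5 of the chain.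

Step 8
Reactants: 16 5,6,7,8-tetramethoxy-2-(5,6,6-trimethoxy-2,4-dioxohexyl)-4H-chromen-4-one (racemic)
Product: 18 2-(2,4-dihydroxy-5-methoxyphenyl)-5,6,7,8-tetramethoxy-4H-chromen-4-one, via 2-[(5-methoxy-4-oxo-4H-pyran-2-yl)methyl]-5,6,7,8-tetramethoxy-4H-chromen-4-one 17 (not isolated)
Conditions: TFA–H2O (9:1), rt, evaporate; NaOMe, MeOH, 60 °C, Ar; aq. HCl to pH 3
Reagents that add atoms: none
Why: Aqueous acid hydrolyses the C6' acetal and the freed 3,5-dioxo aldehyde closes through the C2' enol oxygen to γ-pyrone 17, an isomer of the target; unmasking comes first because an acetal is inert to alkoxide and the C5'–H of the enolate polyanion is too weakly acidic to expel methanol. Methoxide then adds to the unsubstituted pyrone carbon (C6') and reopens the ring to a C5'=C6' β-methoxy enone, whereupon the C1' carbanion, stabilised by the C2' carbonyl and vinylogously by the C4 carbonyl of ring C, attacks C6' and expels methoxide. Ring B thus closes in a 6-endo-trig addition–elimination that forms the C1'–C6' bond, and enolisation of the C2' and C4' ketones gives the arene irreversibly; no stereocentre is formed and the one at C5' is erased. The closest known reaction type is the base-induced conversion of γ-pyrones and their open 1,3,5-tricarbonyl forms into resorcinols (biomimetic polyketide aldol aromatisation). The step needs C- over O-cyclisation and C1' over C3' attack: C3' could only close a four-membered ring, O-closure merely returns pyrone 17, which reopens, and only the carbocycle can aromatise. Because the methoxy-bearing chain carbon becomes C5', the 5'-OMe is set apart from the free 2'- and 4'-phenols without protecting groups.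

Compound list
1 | 1,2,3,4-tetramethoxybenzene | COc1ccc(OC)c(OC)c1OC | starting material
2 | (2,3,4,5-tetramethoxyphenyl)lithium | [Li]c1cc(OC)c(OC)c(OC)c1OC | intermediate (not isolated)
3 | dimethyl (2,3,4,5-tetramethoxyphenyl)boronate | COB(OC)c1cc(OC)c(OC)c(OC)c1OC | intermediate (not isolated)
4 | 2,3,4,5-tetramethoxyphenol | Oc1cc(OC)c(OC)c(OC)c1OC | intermediate
5 | difluoroboron chelate of 1-(2-hydroxy-3,4,5,6-tetramethoxyphenyl)ethanone (six-membered O–B–O ring through phenolate and carbonyl oxygen) | CC1=[O+][B-](F)(F)Oc2c(OC)c(OC)c(OC)c(OC)c12 | intermediate (not isolated)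
6 | 1-(2-hydroxy-3,4,5,6-tetramethoxyphenyl)ethanone | CC(=O)c1c(O)c(OC)c(OC)c(OC)c1OC | intermediate
7 | 1-(2-hydroxy-3,4,5,6-tetramethoxyphenyl)butane-1,3-dione | CC(=O)CC(=O)c1c(O)c(OC)c(OC)c(OC)c1OC | intermediate (not isolated)
8 | 5,6,7,8-tetramethoxy-2-methyl-4H-chromen-4-one | Cc1cc(=O)c2c(OC)c(OC)c(OC)c(OC)c2o1 | intermediate
9 | lithium dienolate of 8, deprotonated at the 2-methyl group (drawn as the carbanion form) | [Li+].[CH2-]c1cc(=O)c2c(OC)c(OC)c(OC)c(OC)c2o1 | intermediate (not isolated)
10 | 5,6,7,8-tetramethoxy-2-(2-oxopropyl)-4H-chromen-4-one | CC(=O)Cc1cc(=O)c2c(OC)c(OC)c(OC)c(OC)c2o1 | intermediate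
11 | methyl methoxyacetate | COCC(=O)OC | starting material
12 | sodium enolate of methyl 2-methoxy-3-oxopropanoate (drawn as the carbanion form) | [Na+].COC(=O)[C-](OC)C=O | intermediate (not isolated)
13 | methyl 2,3,3-trimethoxypropanoate (racemic) | COC(OC)C(OC)C(=O)OC | intermediate
14 | N,2,3,3-tetramethoxy-N-methylpropanamide (racemic) | COC(OC)C(OC)C(=O)N(C)OC | intermediate
15 | dilithium dianion of 10, deprotonated at C1' and at the terminal methyl (drawn as the carbanion form) | [Li+].[Li+].[CH2-]C(=O)[CH-]c1cc(=O)c2c(OC)c(OC)c(OC)c(OC)c2o1 | intermediate (not isolated)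
16 | 5,6,7,8-tetramethoxy-2-(5,6,6-trimethoxy-2,4-dioxohexyl)-4H-chromen-4-one (racemic) | COC(OC)C(OC)C(=O)CC(=O)Cc1cc(=O)c2c(OC)c(OC)c(OC)c(OC)c2o1 | intermediate
17 | 2-[(5-methoxy-4-oxo-4H-pyran-2-yl)methyl]-5,6,7,8-tetramethoxy-4H-chromen-4-one | COc1coc(Cc2cc(=O)c3c(OC)c(OC)c(OC)c(OC)c3o2)cc1=O | intermediate (not isolated)
18 | 2-(2,4-dihydroxy-5-methoxyphenyl)-5,6,7,8-tetramethoxy-4H-chromen-4-one | COc1cc(-c2cc(=O)c3c(OC)c(OC)c(OC)c(OC)c3o2)c(O)cc1O | target

Total steps: 8. Longest linear sequence: 6 steps (1, 2, 3, 4, 7, 8); the amide branch (steps 5 and 6) joins at step 7.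

Steps most likely to fail

Step 8. Ring opening of the pyrone by methoxide may be slow, and the electron-rich phenolates may degrade or the chromone ring may be attacked before the carbocycle forms. The fallback brings ring B in preformed; it sets out from 6 and returns at 18. 2,4-Dihydroxy-5-methoxybenzaldehyde (assumed purchasable) would be benzylated twice (BnBr, K2CO3, DMF) to 2,4-bis(benzyloxy)-5-methoxybenzaldehyde F1. Claisen–Schmidt condensation of 6 with F1 (KOH, EtOH) should give (E)-3-[2,4-bis(benzyloxy)-5-methoxyphenyl]-1-(2-hydroxy-3,4,5,6-tetramethoxyphenyl)prop-2-en-1-one F2. Oxidative cyclisation (catalytic I2, DMSO, 120 °C) should give 2-[2,4-bis(benzyloxy)-5-methoxyphenyl]-5,6,7,8-tetramethoxy-4H-chromen-4-one F3. Hydrogenolysis (H2, Pd/C, 10% palladium on carbon, EtOAc/MeOH) would remove both benzyl groups to give 18.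

Step 7. Proton transfer from the α-C–H of 14 to the dianion, followed by loss of methoxide from the acetal, or incomplete second deprotonation with reaction at C1', may erode the acylation. The fallback replaces acylation by aldol addition and oxidation; it sets out from 10 and 14 and returns at 16. Reduction of 14 (i-Bu2AlH, THF, −78 °C) should give 2,3,3-trimethoxypropanal (racemic) F4. Dianion 15, made from 10 as in step 7, would add to F4 at −78 °C to give 2-(4-hydroxy-5,6,6-trimethoxy-2-oxohexyl)-5,6,7,8-tetramethoxy-4H-chromen-4-one (mixture of diastereomers) F5; the alkoxide product cannot quench the dianion. Oxidation of the β-hydroxy ketone (Dess–Martin periodinane, NaHCO3, CH2Cl2) should give 16.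

Step 4. Conjugate addition of the lithiated chromone to C2 of not yet deprotonated 8 (self-condensation), or deprotonation at the wrong site, may compete with acylation. The fallback avoids lateral metalation; it sets out from 6 and returns at 10. Claisen condensation of 6 with ethyl 2-(2-methyl-1,3-dioxolan-2-yl)acetate (purchasable; NaH, THF, 65 °C) should give 1-(2-hydroxy-3,4,5,6-tetramethoxyphenyl)-4-(2-methyl-1,3-dioxolan-2-yl)butane-1,3-dione F6. Cyclodehydration (catalytic TsOH, toluene, reflux) should give 5,6,7,8-tetramethoxy-2-[(2-methyl-1,3-dioxolan-2-yl)methyl]-4H-chromen-4-one F7, and ketal hydrolysis (1 M HCl, THF, rt) would give 10.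

Further compounds
F1 | step 8 | 2,4-bis(benzyloxy)-5-methoxybenzaldehyde | COc1cc(C=O)c(OCc2ccccc2)cc1OCc1ccccc1
F2 | step 8 | (E)-3-[2,4-bis(benzyloxy)-5-methoxyphenyl]-1-(2-hydroxy-3,4,5,6-tetramethoxyphenyl)prop-2-en-1-one | COc1cc(/C=C/C(=O)c2c(O)c(OC)c(OC)c(OC)c2OC)c(OCc2ccccc2)cc1OCc1ccccc1
F3 | step 8 | 2-[2,4-bis(benzyloxy)-5-methoxyphenyl]-5,6,7,8-tetramethoxy-4H-chromen-4-one | COc1cc(-c2cc(=O)c3c(OC)c(OC)c(OC)c(OC)c3o2)c(OCc2ccccc2)cc1OCc1ccccc1
F4 | step 7 | 2,3,3-trimethoxypropanal (racemic) | COC(OC)C(OC)C=O
F5 | step 7 | 2-(4-hydroxy-5,6,6-trimethoxy-2-oxohexyl)-5,6,7,8-tetramethoxy-4H-chromen-4-one (mixture of diastereomers, racemic) | COC(OC)C(OC)C(O)CC(=O)Cc1cc(=O)c2c(OC)c(OC)c(OC)c(OC)c2o1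
F6 | step 4 | 1-(2-hydroxy-3,4,5,6-tetramethoxyphenyl)-4-(2-methyl-1,3-dioxolan-2-yl)butane-1,3-dione | CC1(CC(=O)CC(=O)c2c(O)c(OC)c(OC)c(OC)c2OC)OCCO1
F7 | step 4 | 5,6,7,8-tetramethoxy-2-[(2-methyl-1,3-dioxolan-2-yl)methyl]-4H-chromen-4-one | CC1(Cc2cc(=O)c3c(OC)c(OC)c(OC)c(OC)c3o2)OCCO1
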